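**Retrosynthetic overview**
1. Target 24 ⇐ double decarboxylation and air oxidation of the bis(β-keto ester) 22 ⇐ ipso-C-allylation of diester 20 with the C40 allylic acetate 16, then C-methylation (prenyl first, methyl second, as in menaquinone biosynthesis).
2. The oxygenated ring of 20 is the only ring formed: Claisen acylation and Dieckmann closure of an o-succinylbenzoate-type keto ester from dimethyl phthalate and dimethyl succinate. The benzo ring is bought.
3. Chain 16 ⇐ C5 head 14 + saturated C15 triad 7 + C15 farnesyl linchpin 3 + isopentyl Grignard 4, joined by three copper-catalysed Grignard/allyl couplings.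
4. All three stereocentres come from one Ir-catalysed asymmetric hydrogenation of 12-hydroxyfarnesyl acetate 2, which also feeds the unsaturated tail.

Assumption: isomerically pure (2E,6E)-farnesyl acetate (1) is bought as such.
Abbreviation: Ir-cat = [Ir(cod)L][B(C6H3(CF3)2)4], cod = cycloocta-1,5-diene, L = 7-[bis(2-methylphenyl)phosphanyloxy]-2-phenyl-6,7-dihydro-5H-cyclopenta[b]pyridine, used as the antipode that reduces (2E,6E)-farnesol to (3S,7S)-3,7,11-trimethyldodecan-1-ol.

**Route**

Step 1
Reactants: 1 (2E,6E)-3,7,11-trimethyldodeca-2,6,10-trien-1-yl acetate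
Product: 2 (2E,6E,10E)-12-hydroxy-3,7,11-trimethyldodeca-2,6,10-trien-1-yl acetate
Conditions: SeO2 (0.2 equiv), t-BuOOH (3 equiv), salicylic acid (0.1 equiv), CH2Cl2, 0 °C → rt, run to about 60% conversion and recycle 1
Reagents that add atoms: tert-butyl hydroperoxide, CC(C)(C)OO (terminal oxidant); selenium dioxide, O=[Se]=O (passes the oxygen on and is regenerated)
Why: Sharpless SeO2/t-BuOOH allylic oxidation (ene reaction then [2,3]-shift) attacks the terminal, most electron-rich olefin at its E-methyl group, giving the E-allylic alcohol and leaving the allylic acetate alone.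

Step 2
Reactants: 2 (2E,6E,10E)-12-hydroxy-3,7,11-trimethyldodeca-2,6,10-trien-1-yl acetate
Product: 3 (2E,6E,10E)-12-bromo-3,7,11-trimethyldodeca-2,6,10-trien-1-yl acetate
Conditions: CBr4, PPh3, CH2Cl2, 0 °C
Reagents that add atoms: carbon tetrabromide, BrC(Br)(Br)Br
Why: Appel bromination converts the primary allylic alcohol under neutral conditions without allylic shift or E/Z change, and the acetate is inert.

Step 3
Reactants: 3 (2E,6E,10E)-12-bromo-3,7,11-trimethyldodeca-2,6,10-trien-1-yl acetate; 4 3-methylbutylmagnesium bromide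
Product: 5 (2E,6E,10E)-3,7,11,15-tetramethylhexadeca-2,6,10-trien-1-yl acetate
Conditions: Li2CuCl4 (5 mol %), THF, −78 → −40 °C, 4 (1.05 equiv) added slowly
Reagents that add atoms: none
Why: Kochi-type copper-catalysed Grignard coupling displaces the allylic bromide by SN2 with retention of the E-olefin far faster at −78 °C than the allylic acetate or its carbonyl reacts, which installs the saturated terminus.

Step 4
Reactants: 2 (2E,6E,10E)-12-hydroxy-3,7,11-trimethyldodeca-2,6,10-trien-1-yl acetate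
Product: 6 (3S,7R,11R)-12-hydroxy-3,7,11-trimethyldodecyl acetate
Conditions: H2 (50 bar), Ir-cat (1 mol %), CH2Cl2, 25 °C
Reagents that add atoms: none
Why: Pfaltz-type iridium-catalysed asymmetric hydrogenation of trisubstituted olefins reduces all three E-olefins on the same face, because each presents the same local shape (vinylic H on the head-side carbon, methyl on the tail-side carbon), so C3, C7 and C11 are set together in the sense this antipode shows with farnesol (3S,7S there; 3S,7R,11R here only through CIP priorities).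

Step 5
Reactants: 6 (3S,7R,11R)-12-hydroxy-3,7,11-trimethyldodecyl acetate
Product: 7 (3S,7R,11R)-12-bromo-3,7,11-trimethyldodecyl acetate
Conditions: CBr4, PPh3, CH2Cl2, 0 °C → rt
Reagents that add atoms: carbon tetrabromide, BrC(Br)(Br)Br
Why: Appel reaction at the primary carbinol C12; the neighbouring stereocentre C11 is not part of the SN2 event and the acetate survives.

Step 6
Reactants: 7 (3S,7R,11R)-12-bromo-3,7,11-trimethyldodecyl acetate; 5 (2E,6E,10E)-3,7,11,15-tetramethylhexadeca-2,6,10-trien-1-yl acetate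
Product: 10 (3S,7S,11R,14E,18E,22E)-3,7,11,15,19,23,27-heptamethyloctacosa-14,18,22-trien-1-ol, via chloromagnesium alkoxide 8 (not isolated), via alkoxide Grignard reagent 9 (not isolated)
Conditions: MeMgCl (2.05 equiv), THF, −20 °C; then Mg turnings, THF, 45 °C; then added quickly to 5 (1.1 equiv) and Li2CuCl4 (5 mol %), THF, −10 → 0 °C; aq. NH4Cl
Reagents that add atoms: methylmagnesium chloride, C[Mg]Cl; magnesium, [Mg] (their atoms stay only in the unisolated intermediates 8 and 9)
Why: MeMgCl cleaves the acetate to a magnesium alkoxide (Normant-type masked alcohol), magnesium inserts into the C–Br bond, and Fouquet–Schlosser copper-catalysed coupling with the primary allylic acetate goes by SN2 at CH2 (the SN2′ path would build a quaternary carbon) with the E-olefin kept.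

Step 7
Reactants: 10 (3S,7S,11R,14E,18E,22E)-3,7,11,15,19,23,27-heptamethyloctacosa-14,18,22-trien-1-ol
Product: 11 (3S,7S,11R,14E,18E,22E)-1-bromo-3,7,11,15,19,23,27-heptamethyloctacosa-14,18,22-triene (numbered from the C–Br end)
Conditions: CBr4, PPh3, CH2Cl2, 0 °C
Reagents that add atoms: carbon tetrabromide, BrC(Br)(Br)Br
Why: Appel bromination of an unhindered primary alcohol; the isolated trisubstituted olefins and the stereocentres are inert.

Step 8
Reactants: 12 3-methylbut-2-en-1-yl acetate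
Product: 13 (2E)-4-hydroxy-3-methylbut-2-en-1-yl acetate
Conditions: SeO2 (0.2 equiv), t-BuOOH (3 equiv), salicylic acid (0.1 equiv), CH2Cl2, rt
Reagents that add atoms: tert-butyl hydroperoxide, CC(C)(C)OO (terminal oxidant); selenium dioxide, O=[Se]=O (passes the oxygen on and is regenerated)
Why: The same Sharpless allylic oxidation hydroxylates the E-methyl group only, which fixes the 2E geometry of the future first prenyl unit.

Step 9
Reactants: 13 (2E)-4-hydroxy-3-methylbut-2-en-1-yl acetate
Product: 14 (2E)-4-bromo-3-methylbut-2-en-1-yl acetate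
Conditions: CBr4, PPh3, CH2Cl2, 0 °C
Reagents that add atoms: carbon tetrabromide, BrC(Br)(Br)Br
Why: Appel bromination of the allylic alcohol without transposition or loss of E geometry.

Step 10
Reactants: 11 (3S,7S,11R,14E,18E,22E)-1-bromo-3,7,11,15,19,23,27-heptamethyloctacosa-14,18,22-triene; 14 (2E)-4-bromo-3-methylbut-2-en-1-yl acetate
Product: 16 (2E,7S,11R,15R,18E,22E,26E)-3,7,11,15,19,23,27,31-octamethyldotriaconta-2,18,22,26-tetraen-1-yl acetate, via Grignard reagent 15 (not isolated)
Conditions: Mg turnings, THF, 45 °C; then added slowly to 14 (1.5 equiv) and Li2CuCl4 (5 mol %), THF, −78 → −40 °C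
Reagents that add atoms: magnesium, [Mg] (stays only in the unisolated intermediate 15)
Why: Grignard formation (the olefins are too remote to cyclise) then Kochi copper-catalysed SN2 coupling at the allylic bromide with inverse addition, so the Grignard reagent is never in excess over the acetate, gives the complete C40 chain with 2E retained.

Step 11
Reactants: 17 dimethyl benzene-1,2-dicarboxylate; 18 dimethyl butanedioate
Product: 20 dimethyl 1,4-dihydroxynaphthalene-2,3-dicarboxylate, via keto triester 19 (not isolated)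
Conditions: NaH (2.5 equiv), MeOH (cat.), THF, reflux; then aq. HCl
Reagents that add atoms: none
Why: Claisen acylation of the succinate enolate gives the o-succinylbenzoate-type keto triester, whose Dieckmann closure (ester α-carbon onto the aryl ester, the same bond and polarity as the enzymatic o-succinylbenzoate → 1,4-dihydroxy-2-naphthoate step) is driven by aromatisation and deprotonation of the product.

Step 12
Reactants: 20 dimethyl 1,4-dihydroxynaphthalene-2,3-dicarboxylate; 16 (2E,7S,11R,15R,18E,22E,26E)-3,7,11,15,19,23,27,31-octamethyldotriaconta-2,18,22,26-tetraen-1-yl acetate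
Product: 22 dimethyl 2-methyl-3-[(2E,7S,11R,15R,18E,22E,26E)-3,7,11,15,19,23,27,31-octamethyldotriaconta-2,18,22,26-tetraen-1-yl]-1,4-dioxo-1,2,3,4-tetrahydronaphthalene-2,3-dicarboxylate (mixture at C2/C3), via monoallylated keto diester 21 (not isolated)
Conditions: 20 (1.3 equiv), NaH (1.3 equiv), THF, 0 °C; Pd(PPh3)4 (5 mol %), 16 (1.0 equiv), THF, 45 °C, Ar; then NaH (1.5 equiv), MeI (4 equiv), 0 °C → rt
Reagents that add atoms: iodomethane, CI
Why: Proposed new method: the sodium salt of 20 acts as a cyclic β-keto ester enolate (its diketo tautomer lies close in energy), so the π-allyl complex formed from 16 and zerovalent palladium is attacked at its CH2 terminus by C2 (O-allylation is reversible, C-allylation is not; C2 and C3 are equivalent; the syn π-allyl keeps 2E), and the now non-aromatic β-keto ester 21 is C-methylated by MeI, the closest known reactions being Tsuji–Trost allylation of cyclic β-keto esters, palladium-catalysed allylic dearomatisation of naphthols and alkylation of 2-carbomethoxy-1-tetralone.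

Step 13
Reactants: 22 dimethyl 2-methyl-3-[(2E,7S,11R,15R,18E,22E,26E)-3,7,11,15,19,23,27,31-octamethyldotriaconta-2,18,22,26-tetraen-1-yl]-1,4-dioxo-1,2,3,4-tetrahydronaphthalene-2,3-dicarboxylate
Product: 24 2-methyl-3-[(2E,7S,11R,15R,18E,22E,26E)-3,7,11,15,19,23,27,31-octamethyldotriaconta-2,18,22,26-tetraen-1-yl]naphthalene-1,4-dione, via menaquinol 23 (not isolated)
Conditions: LiCl (6 equiv), H2O (4 equiv), DMSO, 140 °C, Ar, dark; then air, rt
Reagents that add atoms: none
Why: Double Krapcho dealkoxycarbonylation (chloride SN2 at both ester methyls, CO2 loss from both β-keto carboxylates) erases the two ring stereocentres and gives the naphthalenediol, which air oxidises to the quinone while the remote stereocentres and E-olefins are untouched.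

**Compound list**
1 | (2E,6E)-3,7,11-trimethyldodeca-2,6,10-trien-1-yl acetate | CC(=O)OC/C=C(\C)CC/C=C(\C)CCC=C(C)C | starting material
2 | (2E,6E,10E)-12-hydroxy-3,7,11-trimethyldodeca-2,6,10-trien-1-yl acetate | CC(=O)OC/C=C(\C)CC/C=C(\C)CC/C=C(\C)CO | intermediate
3 | (2E,6E,10E)-12-bromo-3,7,11-trimethyldodeca-2,6,10-trien-1-yl acetate | CC(=O)OC/C=C(\C)CC/C=C(\C)CC/C=C(\C)CBr | intermediate
4 | 3-methylbutylmagnesium bromide | CC(C)CC[Mg]Br | starting material
5 | (2E,6E,10E)-3,7,11,15-tetramethylhexadeca-2,6,10-trien-1-yl acetate | CC(=O)OC/C=C(\C)CC/C=C(\C)CC/C=C(\C)CCCC(C)C | intermediate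
6 | (3S,7R,11R)-12-hydroxy-3,7,11-trimethyldodecyl acetate | CC(=O)OCC[C@@H](C)CCC[C@@H](C)CCC[C@@H](C)CO | intermediate
7 | (3S,7R,11R)-12-bromo-3,7,11-trimethyldodecyl acetate | CC(=O)OCC[C@@H](C)CCC[C@@H](C)CCC[C@@H](C)CBr | intermediate
8 | chloromagnesium (3S,7R,11R)-12-bromo-3,7,11-trimethyldodecan-1-olate | Cl[Mg]OCC[C@@H](C)CCC[C@@H](C)CCC[C@@H](C)CBr | intermediate (not isolated)
9 | [(2R,6R,10S)-12-(chloromagnesiooxy)-2,6,10-trimethyldodecyl]magnesium bromide | Cl[Mg]OCC[C@@H](C)CCC[C@@H](C)CCC[C@@H](C)C[Mg]Br | intermediate (not isolated)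
10 | (3S,7S,11R,14E,18E,22E)-3,7,11,15,19,23,27-heptamethyloctacosa-14,18,22-trien-1-ol | OCC[C@@H](C)CCC[C@@H](C)CCC[C@@H](C)CC/C=C(\C)CC/C=C(\C)CC/C=C(\C)CCCC(C)C | intermediate
11 | (3S,7S,11R,14E,18E,22E)-1-bromo-3,7,11,15,19,23,27-heptamethyloctacosa-14,18,22-triene | BrCC[C@@H](C)CCC[C@@H](C)CCC[C@@H](C)CC/C=C(\C)CC/C=C(\C)CC/C=C(\C)CCCC(C)C | intermediate
12 | 3-methylbut-2-en-1-yl acetate | CC(=O)OCC=C(C)C | starting material
13 | (2E)-4-hydroxy-3-methylbut-2-en-1-yl acetate | CC(=O)OC/C=C(\C)CO | intermediate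
14 | (2E)-4-bromo-3-methylbut-2-en-1-yl acetate | CC(=O)OC/C=C(\C)CBr | intermediate
15 | [(3S,7S,11R,14E,18E,22E)-3,7,11,15,19,23,27-heptamethyloctacosa-14,18,22-trien-1-yl]magnesium bromide | Br[Mg]CC[C@@H](C)CCC[C@@H](C)CCC[C@@H](C)CC/C=C(\C)CC/C=C(\C)CC/C=C(\C)CCCC(C)C | intermediate (not isolated)
16 | (2E,7S,11R,15R,18E,22E,26E)-3,7,11,15,19,23,27,31-octamethyldotriaconta-2,18,22,26-tetraen-1-yl acetate | CC(=O)OC/C=C(\C)CCC[C@@H](C)CCC[C@@H](C)CCC[C@@H](C)CC/C=C(\C)CC/C=C(\C)CC/C=C(\C)CCCC(C)C | intermediate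
17 | dimethyl benzene-1,2-dicarboxylate (dimethyl phthalate) | COC(=O)c1ccccc1C(=O)OC | starting material
18 | dimethyl butanedioate (dimethyl succinate) | COC(=O)CCC(=O)OC | starting material
19 | dimethyl 2-[2-(methoxycarbonyl)benzoyl]butanedioate (racemic) | COC(=O)CC(C(=O)OC)C(=O)c1ccccc1C(=O)OC | intermediate (not isolated)
20 | dimethyl 1,4-dihydroxynaphthalene-2,3-dicarboxylate | COC(=O)c1c(O)c2ccccc2c(O)c1C(=O)OC | intermediate
21 | dimethyl 2-[(2E,7S,11R,15R,18E,22E,26E)-3,7,11,15,19,23,27,31-octamethyldotriaconta-2,18,22,26-tetraen-1-yl]-1,4-dioxo-1,2,3,4-tetrahydronaphthalene-2,3-dicarboxylate (ring C2/C3 not controlled) | COC(=O)C1C(=O)c2ccccc2C(=O)C1(C/C=C(\C)CCC[C@@H](C)CCC[C@@H](C)CCC[C@@H](C)CC/C=C(\C)CC/C=C(\C)CC/C=C(\C)CCCC(C)C)C(=O)OC | intermediate (not isolated)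
22 | dimethyl 2-methyl-3-[(2E,7S,11R,15R,18E,22E,26E)-3,7,11,15,19,23,27,31-octamethyldotriaconta-2,18,22,26-tetraen-1-yl]-1,4-dioxo-1,2,3,4-tetrahydronaphthalene-2,3-dicarboxylate (ring C2/C3 not controlled) | COC(=O)C1(C)C(=O)c2ccccc2C(=O)C1(C/C=C(\C)CCC[C@@H](C)CCC[C@@H](C)CCC[C@@H](C)CC/C=C(\C)CC/C=C(\C)CC/C=C(\C)CCCC(C)C)C(=O)OC | intermediate
23 | 2-methyl-3-[(2E,7S,11R,15R,18E,22E,26E)-3,7,11,15,19,23,27,31-octamethyldotriaconta-2,18,22,26-tetraen-1-yl]naphthalene-1,4-diol | Cc1c(C/C=C(\C)CCC[C@@H](C)CCC[C@@H](C)CCC[C@@H](C)CC/C=C(\C)CC/C=C(\C)CC/C=C(\C)CCCC(C)C)c(O)c2ccccc2c1O | intermediate (not isolated)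
24 | 2-methyl-3-[(2E,7S,11R,15R,18E,22E,26E)-3,7,11,15,19,23,27,31-octamethyldotriaconta-2,18,22,26-tetraen-1-yl]naphthalene-1,4-dione | CC1=C(C/C=C(\C)CCC[C@@H](C)CCC[C@@H](C)CCC[C@@H](C)CC/C=C(\C)CC/C=C(\C)CC/C=C(\C)CCCC(C)C)C(=O)c2ccccc2C1=O | target

**Totals**
Total step count: 13. Longest linear sequence: 8 steps (1, 4, 5, 6, 7, 10, 12, 13).

**Steps most likely to fail, with fallbacks**

Step 4 (three stereocentres in one hydrogenation). The terminal 2-methylallylic alcohol is the olefin least covered by farnesol precedent and may reduce with lower selectivity or isomerise. The fallback sets the centres in two stages by two mechanisms. It sets out from 2: hydroxyl-directed hydrogenation with Ru(OAc)2(BINAP) (BINAP = 2,2′-bis(diphenylphosphino)-1,1′-binaphthyl, antipode chosen to give 11R; H2 30 bar, MeOH) reduces only the olefin next to the free OH. This gives (2E,6E,11R)-12-hydroxy-3,7,11-trimethyldodeca-2,6-dien-1-yl acetate F1. Ir-cat and H2 then reduce the two remaining olefins, now a plain farnesyl-acetate-type diene, and the sequence comes back to the route at 6.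

Step 6 (alkoxide Grignard reagent with an allylic acetate). Attack at the acetate carbonyl or SN2′ substitution could compete. The fallback replaces the copper coupling by a sulfone union. It sets out from 5 and 7. Sodium 4-methylbenzenesulfinate with Pd(PPh3)4 (cat.) in THF/MeOH turns 5 into 1-methyl-4-{[(2E,6E,10E)-3,7,11,15-tetramethylhexadeca-2,6,10-trien-1-yl]sulfonyl}benzene F2. K2CO3/MeOH turns 7 into (3S,7R,11R)-12-bromo-3,7,11-trimethyldodecan-1-ol F3. F2 and F3 with n-BuLi (2.1 equiv, THF/DMPU, −78 → 0 °C) give, by alkylation of the α-sulfonyl carbanion at the primary bromide, (3S,7R,11R,14E,18E,22E)-3,7,11,15,19,23,27-heptamethyl-13-(4-methylbenzenesulfonyl)octacosa-14,18,22-trien-1-ol F4 as a C13 epimer mixture. Reductive desulfonylation with LiBHEt3 and PdCl2[Ph2P(CH2)3PPh2] (cat.), which keeps olefin position and geometry, comes back to the route at 10.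

Step 12 (ipso-C-allylation then methylation). Persistent O-allylation, diene formation from the π-allyl complex or partial 2E/2Z erosion could spoil it. The fallback puts the chain on the succinate before the ring is built. It sets out from 16. K2CO3/MeOH gives (2E,7S,11R,15R,18E,22E,26E)-3,7,11,15,19,23,27,31-octamethyldotriaconta-2,18,22,26-tetraen-1-ol F5. PBr3 in Et2O at −10 °C gives (2E,7S,11R,15R,18E,22E,26E)-1-bromo-3,7,11,15,19,23,27,31-octamethyldotriaconta-2,18,22,26-tetraene F6. The lithium enolate of 18 (LDA, THF, −78 °C) is alkylated by F6 to dimethyl 2-[(2E,7S,11R,15R,18E,22E,26E)-3,7,11,15,19,23,27,31-octamethyldotriaconta-2,18,22,26-tetraen-1-yl]butanedioate F7. Claisen/Dieckmann condensation of F7 with 17 (NaH, THF, reflux) closes the ring on the chain-bearing succinate and comes back to the route at 21, which is methylated to 22 with NaH/MeI as in the second half of step 12.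

**Further compounds**
F1 | step 4 | (2E,6E,11R)-12-hydroxy-3,7,11-trimethyldodeca-2,6-dien-1-yl acetate | CC(=O)OC/C=C(\C)CC/C=C(\C)CCC[C@@H](C)CO
F2 | step 6 | 1-methyl-4-{[(2E,6E,10E)-3,7,11,15-tetramethylhexadeca-2,6,10-trien-1-yl]sulfonyl}benzene | Cc1ccc(cc1)S(=O)(=O)C/C=C(\C)CC/C=C(\C)CC/C=C(\C)CCCC(C)C
F3 | step 6 | (3S,7R,11R)-12-bromo-3,7,11-trimethyldodecan-1-ol | OCC[C@@H](C)CCC[C@@H](C)CCC[C@@H](C)CBr
F4 | step 6 | (3S,7R,11R,14E,18E,22E)-3,7,11,15,19,23,27-heptamethyl-13-(4-methylbenzenesulfonyl)octacosa-14,18,22-trien-1-ol (C13 epimers) | OCC[C@@H](C)CCC[C@@H](C)CCC[C@@H](C)CC(S(=O)(=O)c1ccc(C)cc1)/C=C(\C)CC/C=C(\C)CC/C=C(\C)CCCC(C)C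
F5 | step 12 | (2E,7S,11R,15R,18E,22E,26E)-3,7,11,15,19,23,27,31-octamethyldotriaconta-2,18,22,26-tetraen-1-ol | OC/C=C(\C)CCC[C@@H](C)CCC[C@@H](C)CCC[C@@H](C)CC/C=C(\C)CC/C=C(\C)CC/C=C(\C)CCCC(C)C
F6 | step 12 | (2E,7S,11R,15R,18E,22E,26E)-1-bromo-3,7,11,15,19,23,27,31-octamethyldotriaconta-2,18,22,26-tetraene | BrC/C=C(\C)CCC[C@@H](C)CCC[C@@H](C)CCC[C@@H](C)CC/C=C(\C)CC/C=C(\C)CC/C=C(\C)CCCC(C)C
F7 | step 12 | dimethyl 2-[(2E,7S,11R,15R,18E,22E,26E)-3,7,11,15,19,23,27,31-octamethyldotriaconta-2,18,22,26-tetraen-1-yl]butanedioate (succinate C2 not controlled) | COC(=O)CC(C/C=C(\C)CCC[C@@H](C)CCC[C@@H](C)CCC[C@@H](C)CC/C=C(\C)CC/C=C(\C)CC/C=C(\C)CCCC(C)C)C(=O)OC
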